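**Retrosynthetic overview**

1. The target is traced back through its heptabenzyl ether and a Horner–Wadsworth–Emmons cut at the C5 vinyl bond to a C5 aldehyde, and from there to the C5 methyl ester/C6 phenol (a salicylate) of the 2,3-diaryl-2,3-dihydrobenzofuran.
2. Feature used: in ring A the C6 hydroxyl and the C5 carbon substituent are ortho (a salicylate pair) and O1 sits on C7a. Ring A is therefore cut at C4–C5 and C6–C7 into a malonate (C5, C6, ester) and a dihydrofuran whose 2-methyl group becomes C7 and whose 3-formyl group becomes C4; C2, C3 and both aryl groups are already in place.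
3. That 2-methyl-4,5-dihydrofuran-3-carbaldehyde comes, by reduction and oxidation, from the ester made in a [4+1] annulation of a benzylidene acetoacetate with a C2-symmetric chiral benzylsulfonium ylide, which sets the trans (S,S) centres.
4. Ring order: dihydrofuran ring (O1–C2–C3–C3a–C7a) first, benzene ring A second (key step), stilbene arm last.
5. The phenols travel as benzyl ethers (all benzylated building blocks are purchasable), so the final unmasking is a −78 °C BCl3/pentamethylbenzene cleavage rather than a seven-fold demethylation beside the C2 benzylic ether and the alkene.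

Key step: step 8

Assumption: the ylide of the (2S,5S)-thiolanium salt is taken to react with the facial sense usual for benzylidene transfer from this sulfide class to aldehydes, which corresponds to (5S) and, through the trans closure, (4S) in the dihydrofuran; if the sense proves opposite, the (2R,5R)-sulfide made the same way from (2S,5S)-hexane-2,5-diol is used and nothing else changes.

**Route**

Step 1
Reactants: 1 (2R,5R)-hexane-2,5-diol
Product: 2 (2R,5R)-hexane-2,5-diyl dimethanesulfonate
Conditions: MsCl, Et3N, CH2Cl2, −20 → 0 °C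
Reagents that add atoms: methanesulfonyl chloride, CS(=O)(=O)Cl
Why: Mesylation (sulfonate ester formation) takes place at oxygen, so both stereocentres are retained and become SN2 leaving-group carbons.

Step 2
Reactants: 2 (2R,5R)-hexane-2,5-diyl dimethanesulfonate
Product: 3 (2S,5S)-2,5-dimethylthiolane
Conditions: Na2S·9H2O, DMSO, rt; pentane extraction, distillation
Reagents that add atoms: sodium sulfide, [Na+].[Na+].[S-2]
Why: Double SN2 thioetherification (intermolecular displacement, then 5-exo-tet ring closure) inverts both carbinol centres, so the (2R,5R)-bis-mesylate should give the C2-symmetric (2S,5S)-thiolane.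

Step 3
Reactants: 3 (2S,5S)-2,5-dimethylthiolane; 4 3,4-bis(benzyloxy)benzyl chloride
Product: 5 (2S,5S)-1-[3,4-bis(benzyloxy)benzyl]-2,5-dimethylthiolan-1-ium tetrafluoroborate
Conditions: AgBF4, acetone, 0 °C → rt, dark
Reagents that add atoms: silver tetrafluoroborate, [Ag+].F[B-](F)(F)F
Why: S-alkylation of a thioether by a benzylic halide is driven by precipitation of AgCl and leaves a non-nucleophilic counter-ion so that the salt of this electron-rich benzyl group cannot revert; the two sulfur lone pairs of the C2-symmetric thiolane are equivalent, so one sulfonium salt forms and no stereocentre is created.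

Step 4
Reactants: 6 3,5-bis(benzyloxy)benzaldehyde; 7 methyl acetoacetate
Product: 8 methyl 2-[3,5-bis(benzyloxy)benzylidene]-3-oxobutanoate (E/Z mixture)
Conditions: piperidine (10 mol%), AcOH (10 mol%), 4 Å MS, toluene, rt → 40 °C
Reagents that add atoms: none
Why: Knoevenagel condensation of an aromatic aldehyde with a β-ketoester under piperidinium acetate; the E/Z ratio is immaterial because the alkene geometry is erased in the enolate formed in step 5.

Step 5
Reactants: 8 methyl 2-[3,5-bis(benzyloxy)benzylidene]-3-oxobutanoate; 5 (2S,5S)-1-[3,4-bis(benzyloxy)benzyl]-2,5-dimethylthiolan-1-ium tetrafluoroborate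
Product: 10 methyl (4S,5S)-5-[3,4-bis(benzyloxy)phenyl]-4-[3,5-bis(benzyloxy)phenyl]-2-methyl-4,5-dihydrofuran-3-carboxylate, via sulfonium ylide 9 (not isolated)
Conditions: Cs2CO3, MeCN, −20 → 0 °C
Reagents that add atoms: none
Why: Sulfonium ylide [4+1] annulation (Michael addition of the benzylic ylide to C-β of 8, then 5-exo-tet O-alkylation of the β-ketoester enolate at the benzylic carbon with loss of the thiolane), in which the C2-symmetric thiolanium ylide exposes one face of the ylide carbon and so fixes C5, while reversible betaine formation with the aryl groups anti should funnel the closure to the 4,5-trans (4S,5S) ring.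

Step 6
Reactants: 10 methyl (4S,5S)-5-[3,4-bis(benzyloxy)phenyl]-4-[3,5-bis(benzyloxy)phenyl]-2-methyl-4,5-dihydrofuran-3-carboxylate
Product: 11 [(4S,5S)-5-[3,4-bis(benzyloxy)phenyl]-4-[3,5-bis(benzyloxy)phenyl]-2-methyl-4,5-dihydrofuran-3-yl]methanol
Conditions: i-Bu2AlH (2.5 equiv), CH2Cl2, −78 °C; aq. potassium sodium tartrate, Et3N-buffered isolation
Reagents that add atoms: none
Why: 1,2-Hydride reduction of the β-alkoxyacrylate (vinylogous carbonate) ester by an aluminium hydride at low temperature should give the allylic alcohol without touching C4 or C5, and the non-acidic work-up protects the acid-labile hydroxymethyl enol ether.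

Step 7
Reactants: 11 [(4S,5S)-5-[3,4-bis(benzyloxy)phenyl]-4-[3,5-bis(benzyloxy)phenyl]-2-methyl-4,5-dihydrofuran-3-yl]methanol
Product: 12 (4S,5S)-5-[3,4-bis(benzyloxy)phenyl]-4-[3,5-bis(benzyloxy)phenyl]-2-methyl-4,5-dihydrofuran-3-carbaldehyde
Conditions: activated MnO2 (excess), CH2Cl2, rt
Reagents that add atoms: none
Why: MnO2 oxidation of an allylic alcohol under neutral heterogeneous conditions should give the push–pull enal (a vinylogous formate) and leave the stereocentres and benzyl ethers alone.

Step 8
Reactants: 12 (4S,5S)-5-[3,4-bis(benzyloxy)phenyl]-4-[3,5-bis(benzyloxy)phenyl]-2-methyl-4,5-dihydrofuran-3-carbaldehyde; 13 dimethyl malonate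
Product: 16 methyl (2S,3S)-2-[3,4-bis(benzyloxy)phenyl]-3-[3,5-bis(benzyloxy)phenyl]-6-hydroxy-2,3-dihydro-1-benzofuran-5-carboxylate, via alkylidene malonate 14 (not isolated), via cyclohexadienone 15 (not isolated)
Conditions: piperidine (0.2 equiv), AcOH (0.2 equiv), 4 Å MS, toluene, 80 °C; then NaOMe (3 equiv), MeOH/THF, 60 °C; AcOH quench
Reagents that add atoms: none
Why: Proposed new method: piperidinium acetate condenses the malonate with the formyl group (Knoevenagel, new C4=C5 bond; benzofuran numbering of 16 throughout) to the dienyl diester 14, in which the methyl group on C7a is the doubly vinylogous position of a malonate, so that methoxide removes one of its protons and the trienolate carbon (C7) attacks the ester carbonyl held cis to it (new C6–C7 bond), methoxide leaves and the cyclohexadienone 15 enolises to the salicylate 16. The closest known reaction type is the Knoevenagel condensation/vinylogous intramolecular Claisen (Dieckmann-type) benzannulation that fuses salicylate rings onto aromatic 2-methyl-3-formyl heterocycles; it has not been shown on a non-aromatic 2-methyl-4,5-dihydrofuran-3-carbaldehyde, whose methyl group should be easier to deprotonate because no heteroaromatic sextet is disturbed. Ring A closes by a 6-exo-trig acylation (the attacked C=O is exocyclic to the forming ring), after which loss of methoxide and tautomerisation make the sequence irreversible. No stereocentre is formed, and C2–H and C3–H are not conjugated with the diester (a carbanion at C3 would be cross-conjugated), so the trans (2S,3S) array set in step 5 should be carried through unchanged. The selectivity needed is condensation at the aldehyde in preference to conjugate addition of amine, malonate or methoxide at C7a with opening of the enol ether; C7a is fully substituted, the buffered amine is present in small amount and engages the aldehyde as its iminium ion, and any C7a adduct can only revert or re-close whereas aromatisation cannot. Regiochemistry is not an issue because the two ester groups of the symmetric malonate are equivalent and only the C7a methyl group is vinylogously acidic.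

Step 9
Reactants: 16 methyl (2S,3S)-2-[3,4-bis(benzyloxy)phenyl]-3-[3,5-bis(benzyloxy)phenyl]-6-hydroxy-2,3-dihydro-1-benzofuran-5-carboxylate
Product: 17 methyl (2S,3S)-6-(benzyloxy)-2-[3,4-bis(benzyloxy)phenyl]-3-[3,5-bis(benzyloxy)phenyl]-2,3-dihydro-1-benzofuran-5-carboxylate
Conditions: BnBr, K2CO3, DMF, 60 °C
Reagents that add atoms: benzyl bromide, BrCc1ccccc1
Why: Williamson etherification of the salicylate phenol (hydrogen-bonded to the ester, hence gentle heating) masks it for the hydride and olefination steps with the same group as the other phenols.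

Step 10
Reactants: 17 methyl (2S,3S)-6-(benzyloxy)-2-[3,4-bis(benzyloxy)phenyl]-3-[3,5-bis(benzyloxy)phenyl]-2,3-dihydro-1-benzofuran-5-carboxylate
Product: 18 [(2S,3S)-6-(benzyloxy)-2-[3,4-bis(benzyloxy)phenyl]-3-[3,5-bis(benzyloxy)phenyl]-2,3-dihydro-1-benzofuran-5-yl]methanol
Conditions: LiAlH4, THF, 0 °C
Reagents that add atoms: none
Why: LiAlH4 reduction of the aryl ester to the benzylic alcohol; benzyl ethers and the diarylmethine C3–H are inert to hydride.

Step 11
Reactants: 18 [(2S,3S)-6-(benzyloxy)-2-[3,4-bis(benzyloxy)phenyl]-3-[3,5-bis(benzyloxy)phenyl]-2,3-dihydro-1-benzofuran-5-yl]methanol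
Product: 19 (2S,3S)-6-(benzyloxy)-2-[3,4-bis(benzyloxy)phenyl]-3-[3,5-bis(benzyloxy)phenyl]-2,3-dihydro-1-benzofuran-5-carbaldehyde
Conditions: activated MnO2 (excess), CH2Cl2, rt
Reagents that add atoms: none
Why: MnO2 oxidation of an electron-rich benzylic alcohol should stop cleanly at the aldehyde.

Step 12
Reactants: 20 3,5-bis(benzyloxy)benzyl bromide
Product: 21 diethyl [3,5-bis(benzyloxy)benzyl]phosphonate
Conditions: P(OEt)3 (neat), 130 °C
Reagents that add atoms: triethyl phosphite, CCOP(OCC)OCC
Why: Michaelis–Arbuzov reaction of a primary benzylic bromide with triethyl phosphite, driven by loss of volatile bromoethane.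

Step 13
Reactants: 19 (2S,3S)-6-(benzyloxy)-2-[3,4-bis(benzyloxy)phenyl]-3-[3,5-bis(benzyloxy)phenyl]-2,3-dihydro-1-benzofuran-5-carbaldehyde; 21 diethyl [3,5-bis(benzyloxy)benzyl]phosphonate
Product: 22 (2S,3S)-6-(benzyloxy)-2-[3,4-bis(benzyloxy)phenyl]-3-[3,5-bis(benzyloxy)phenyl]-5-{(E)-2-[3,5-bis(benzyloxy)phenyl]ethenyl}-2,3-dihydro-1-benzofuran
Conditions: KOtBu, THF, 0 °C → rt
Reagents that add atoms: none
Why: Horner–Wadsworth–Emmons olefination of an aryl aldehyde with a benzylic phosphonate carbanion should give the (E)-stilbene through the reversible, thermodynamically controlled adduct, and C3–H (a diarylmethine meta to the formyl group) is not deprotonated by KOtBu at 0 °C, so the stereocentres survive.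

Step 14
Reactants: 22 (2S,3S)-6-(benzyloxy)-2-[3,4-bis(benzyloxy)phenyl]-3-[3,5-bis(benzyloxy)phenyl]-5-{(E)-2-[3,5-bis(benzyloxy)phenyl]ethenyl}-2,3-dihydro-1-benzofuran
Product: 23 4-[(2S,3S)-3-(3,5-dihydroxyphenyl)-5-[(E)-2-(3,5-dihydroxyphenyl)ethenyl]-6-hydroxy-2,3-dihydro-1-benzofuran-2-yl]benzene-1,2-diol (CNP0263230.1)
Conditions: BCl3 (1 M in CH2Cl2), pentamethylbenzene, CH2Cl2, −78 °C; MeOH quench at −78 °C
Reagents that add atoms: none
Why: Lewis-acid cleavage of aryl benzyl ethers by BCl3 with pentamethylbenzene as a non-Lewis-basic cation scavenger (Friedel–Crafts capture of each benzyl cation) runs at −78 °C, where the stilbene should not be attacked and, should the C2–O1 benzylic ether open, the tethered phenol re-closes to the favoured trans ring with C3 untouched.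

**Compound list**

1 | (2R,5R)-hexane-2,5-diol | C[C@@H](O)CC[C@@H](C)O | starting material
2 | (2R,5R)-hexane-2,5-diyl dimethanesulfonate | C[C@@H](OS(C)(=O)=O)CC[C@@H](C)OS(C)(=O)=O | intermediate
3 | (2S,5S)-2,5-dimethylthiolane | C[C@H]1CC[C@H](C)S1 | intermediate
4 | 3,4-bis(benzyloxy)benzyl chloride | ClCc1ccc(OCc2ccccc2)c(OCc2ccccc2)c1 | starting material
5 | (2S,5S)-1-[3,4-bis(benzyloxy)benzyl]-2,5-dimethylthiolan-1-ium tetrafluoroborate | C[C@H]1CC[C@H](C)[S+]1Cc1ccc(OCc2ccccc2)c(OCc2ccccc2)c1.F[B-](F)(F)F | intermediate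
6 | 3,5-bis(benzyloxy)benzaldehyde | O=Cc1cc(OCc2ccccc2)cc(OCc2ccccc2)c1 | starting material
7 | methyl acetoacetate | COC(=O)CC(C)=O | starting material
8 | methyl 2-[3,5-bis(benzyloxy)benzylidene]-3-oxobutanoate (E/Z mixture) | COC(=O)C(=Cc1cc(OCc2ccccc2)cc(OCc2ccccc2)c1)C(C)=O | intermediate
9 | [3,4-bis(benzyloxy)phenyl][(2S,5S)-2,5-dimethylthiolan-1-ium-1-yl]methanide (sulfonium ylide) | C[C@H]1CC[C@H](C)[S+]1[CH-]c1ccc(OCc2ccccc2)c(OCc2ccccc2)c1 | intermediate
10 | methyl (4S,5S)-5-[3,4-bis(benzyloxy)phenyl]-4-[3,5-bis(benzyloxy)phenyl]-2-methyl-4,5-dihydrofuran-3-carboxylate | COC(=O)C1=C(C)O[C@H](c2ccc(OCc3ccccc3)c(OCc3ccccc3)c2)[C@H]1c4cc(OCc5ccccc5)cc(OCc5ccccc5)c4 | intermediate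
11 | [(4S,5S)-5-[3,4-bis(benzyloxy)phenyl]-4-[3,5-bis(benzyloxy)phenyl]-2-methyl-4,5-dihydrofuran-3-yl]methanol | OCC1=C(C)O[C@H](c2ccc(OCc3ccccc3)c(OCc3ccccc3)c2)[C@H]1c4cc(OCc5ccccc5)cc(OCc5ccccc5)c4 | intermediate
12 | (4S,5S)-5-[3,4-bis(benzyloxy)phenyl]-4-[3,5-bis(benzyloxy)phenyl]-2-methyl-4,5-dihydrofuran-3-carbaldehyde | O=CC1=C(C)O[C@H](c2ccc(OCc3ccccc3)c(OCc3ccccc3)c2)[C@H]1c4cc(OCc5ccccc5)cc(OCc5ccccc5)c4 | intermediate
13 | dimethyl malonate | COC(=O)CC(=O)OC | starting material
14 | dimethyl 2-{[(4S,5S)-5-[3,4-bis(benzyloxy)phenyl]-4-[3,5-bis(benzyloxy)phenyl]-2-methyl-4,5-dihydrofuran-3-yl]methylidene}propanedioate (alkylidene malonate) | COC(=O)C(=CC1=C(C)O[C@H](c2ccc(OCc3ccccc3)c(OCc3ccccc3)c2)[C@H]1c4cc(OCc5ccccc5)cc(OCc5ccccc5)c4)C(=O)OC | intermediate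
15 | methyl (2S,3S)-2-[3,4-bis(benzyloxy)phenyl]-3-[3,5-bis(benzyloxy)phenyl]-6-oxo-2,3,6,7-tetrahydro-1-benzofuran-5-carboxylate (cyclohexadienone) | COC(=O)C1=CC2=C(CC1=O)O[C@H](c3ccc(OCc4ccccc4)c(OCc4ccccc4)c3)[C@H]2c5cc(OCc6ccccc6)cc(OCc6ccccc6)c5 | intermediate
16 | methyl (2S,3S)-2-[3,4-bis(benzyloxy)phenyl]-3-[3,5-bis(benzyloxy)phenyl]-6-hydroxy-2,3-dihydro-1-benzofuran-5-carboxylate | COC(=O)c1cc2c(cc1O)O[C@H](c3ccc(OCc4ccccc4)c(OCc4ccccc4)c3)[C@H]2c5cc(OCc6ccccc6)cc(OCc6ccccc6)c5 | intermediate
17 | methyl (2S,3S)-6-(benzyloxy)-2-[3,4-bis(benzyloxy)phenyl]-3-[3,5-bis(benzyloxy)phenyl]-2,3-dihydro-1-benzofuran-5-carboxylate | COC(=O)c1cc2c(cc1OCc7ccccc7)O[C@H](c3ccc(OCc4ccccc4)c(OCc4ccccc4)c3)[C@H]2c5cc(OCc6ccccc6)cc(OCc6ccccc6)c5 | intermediate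
18 | [(2S,3S)-6-(benzyloxy)-2-[3,4-bis(benzyloxy)phenyl]-3-[3,5-bis(benzyloxy)phenyl]-2,3-dihydro-1-benzofuran-5-yl]methanol | OCc1cc2c(cc1OCc7ccccc7)O[C@H](c3ccc(OCc4ccccc4)c(OCc4ccccc4)c3)[C@H]2c5cc(OCc6ccccc6)cc(OCc6ccccc6)c5 | intermediate
19 | (2S,3S)-6-(benzyloxy)-2-[3,4-bis(benzyloxy)phenyl]-3-[3,5-bis(benzyloxy)phenyl]-2,3-dihydro-1-benzofuran-5-carbaldehyde | O=Cc1cc2c(cc1OCc7ccccc7)O[C@H](c3ccc(OCc4ccccc4)c(OCc4ccccc4)c3)[C@H]2c5cc(OCc6ccccc6)cc(OCc6ccccc6)c5 | intermediate
20 | 3,5-bis(benzyloxy)benzyl bromide | BrCc1cc(OCc2ccccc2)cc(OCc2ccccc2)c1 | starting material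
21 | diethyl [3,5-bis(benzyloxy)benzyl]phosphonate | CCOP(=O)(Cc1cc(OCc2ccccc2)cc(OCc2ccccc2)c1)OCC | intermediate
22 | (2S,3S)-6-(benzyloxy)-2-[3,4-bis(benzyloxy)phenyl]-3-[3,5-bis(benzyloxy)phenyl]-5-{(E)-2-[3,5-bis(benzyloxy)phenyl]ethenyl}-2,3-dihydro-1-benzofuran | c1(OCc8ccccc8)cc(OCc8ccccc8)cc(/C=C/c2cc3c(cc2OCc7ccccc7)O[C@H](c4ccc(OCc9ccccc9)c(OCc9ccccc9)c4)[C@H]3c5cc(OCc6ccccc6)cc(OCc6ccccc6)c5)c1 | intermediate
23 | 4-[(2S,3S)-3-(3,5-dihydroxyphenyl)-5-[(E)-2-(3,5-dihydroxyphenyl)ethenyl]-6-hydroxy-2,3-dihydro-1-benzofuran-2-yl]benzene-1,2-diol (CNP0263230.1) | Oc1cc(O)cc(/C=C/c2cc3c(cc2O)O[C@H](c2ccc(O)c(O)c2)[C@H]3c2cc(O)cc(O)c2)c1 | target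

**Step count and risks**

Total step count: 14.
Longest linear sequence: 12 steps, counted through the recoverable sulfide branch (1, 2, 3, 5, 6, 7, 8, 9, 10, 11, 13, 14); along the carbon skeleton from 3,5-bis(benzyloxy)benzaldehyde it is 10 steps (4 to 11, 13, 14).

Steps most likely to fail:

Step 8. The condensation may stall on the push–pull aldehyde, or amine, malonate or methoxide may add to C7a and open the enol ether, or a second malonate may add to the dienyl diester, before the vinylogous deprotonation takes place. The fallback uses known chemistry and builds the arene first: it sets out from aldehyde 6 and sulfonium salt 5 and comes back to the route at 16. Aldehyde 6, commercial methyl 2,4-dihydroxybenzoate and sodium p-toluenesulfinate are condensed in aqueous formic acid at C5 of the resorcylate to give the racemic sulfone methyl 5-{[3,5-bis(benzyloxy)phenyl](4-methylbenzenesulfonyl)methyl}-2,4-dihydroxybenzoate F1. With Cs2CO3 in CH2Cl2 at 0 °C, F1 loses sulfinate to the ortho-quinone methide methyl 3-[3,5-bis(benzyloxy)benzylidene]-6-hydroxy-4-oxocyclohexa-1,5-diene-1-carboxylate F2, which is not isolated. The ylide of 5 adds to its methide carbon and the neighbouring phenoxide displaces the thiolane ([4+1] annulation of a sulfonium ylide with an ortho-quinone methide), which should give the trans-dihydrobenzofuran 16 with the chelated C6 hydroxyl left free.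

Step 5. The betaine may close through carbon to a cyclopropane, the electron-rich benzylic ylide may rearrange or fragment before it adds, or the two faces of the ylide may be discriminated poorly, which lowers the enantiomeric purity. The fallback sets out from phosphonate 21 and methyl acetoacetate 7 and comes back at 10. Olefination of commercial 3,4-bis(benzyloxy)benzaldehyde with 21 (KOtBu, THF) gives the stilbene 1,2-bis(benzyloxy)-4-{(E)-2-[3,5-bis(benzyloxy)phenyl]ethenyl}benzene F3. Oxidative radical [3+2] annulation with 7 and Mn(OAc)3·2H2O in AcOH at 70 °C should then give the racemic trans ester: the acetoacetate radical adds to the alkene carbon that carries the 3,5-disubstituted ring, and the benzylic radical beside the para-oxygenated ring is oxidised and trapped by the enol oxygen. The racemate is 10 together with its enantiomer methyl (4R,5R)-5-[3,4-bis(benzyloxy)phenyl]-4-[3,5-bis(benzyloxy)phenyl]-2-methyl-4,5-dihydrofuran-3-carboxylate F4; preparative chromatography on a chiral stationary phase then delivers 10.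

Step 14. Seven-fold cleavage may stop short, benzyl cations that escape the scavenger may C-alkylate the resorcinol rings, the C2–O1 benzylic ether may open under the Lewis acid, and the free heptaphenol may be lost by air oxidation or adsorption during isolation. The fallback sets out from 22 and comes back at 23; it answers the isolation and purification losses but still relies on the BCl3 cleavage itself. After the BCl3/pentamethylbenzene treatment and methanol quench, the crude phenol is not purified but acetylated directly (Ac2O, pyridine, DMAP, 0 °C) to the heptaacetate 4-[(2S,3S)-6-acetoxy-3-(3,5-diacetoxyphenyl)-5-[(E)-2-(3,5-diacetoxyphenyl)ethenyl]-2,3-dihydro-1-benzofuran-2-yl]-1,2-phenylene diacetate F5, which should be stable to air and silica and can be purified by chromatography and crystallisation. Methanolysis with K2CO3 in degassed MeOH at 0 °C, neutralised with an acidic ion-exchange resin and filtered, then releases 23 without aqueous or chromatographic handling of the free phenol.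

**Further compounds**

F1 | step 8 | methyl 5-{[3,5-bis(benzyloxy)phenyl](4-methylbenzenesulfonyl)methyl}-2,4-dihydroxybenzoate (racemic) | COC(=O)c1cc(C(c2cc(OCc3ccccc3)cc(OCc3ccccc3)c2)S(=O)(=O)c4ccc(C)cc4)c(O)cc1O
F2 | step 8 | methyl 3-[3,5-bis(benzyloxy)benzylidene]-6-hydroxy-4-oxocyclohexa-1,5-diene-1-carboxylate (ortho-quinone methide, not isolated) | COC(=O)C1=CC(=Cc2cc(OCc3ccccc3)cc(OCc3ccccc3)c2)C(=O)C=C1O
F3 | step 5 | 1,2-bis(benzyloxy)-4-{(E)-2-[3,5-bis(benzyloxy)phenyl]ethenyl}benzene | c1(OCc2ccccc2)cc(OCc2ccccc2)cc(/C=C/c3ccc(OCc2ccccc2)c(OCc2ccccc2)c3)c1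
F4 | step 5 | methyl (4R,5R)-5-[3,4-bis(benzyloxy)phenyl]-4-[3,5-bis(benzyloxy)phenyl]-2-methyl-4,5-dihydrofuran-3-carboxylate | COC(=O)C1=C(C)O[C@@H](c2ccc(OCc3ccccc3)c(OCc3ccccc3)c2)[C@@H]1c4cc(OCc5ccccc5)cc(OCc5ccccc5)c4
F5 | step 14 | 4-[(2S,3S)-6-acetoxy-3-(3,5-diacetoxyphenyl)-5-[(E)-2-(3,5-diacetoxyphenyl)ethenyl]-2,3-dihydro-1-benzofuran-2-yl]-1,2-phenylene diacetate | CC(=O)Oc1cc(OC(C)=O)cc(/C=C/c2cc3c(cc2OC(C)=O)O[C@H](c4ccc(OC(C)=O)c(OC(C)=O)c4)[C@H]3c5cc(OC(C)=O)cc(OC(C)=O)c5)c1
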